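Remark on the chemistry: (−)-shikimic acid is taken as the (3R,4S,5R) acid; its C3, C4, C5 and C1 become C1, C6, C5 and C3 of ring A, and its carboxyl carbon becomes C10.

## Structural features

The target is a cis-fused bicycle: a cyclohexene (ring A, C1–C6) that carries an α-methylene-γ-butyrolactone (ring B: O5, C7, C8, C6, C5, with the exocyclic methylene C9 on C8) across the C5–C6 bond. Ring A holds a tetrasubstituted C2=C3 double bond; C3 bears the hydroxymethyl carbon C10 and C2 bears the 5-hydroxypentan-2-yl chain (C1′–C4′ plus a methyl group on C1′). Three ring stereocentres stand side by side, C5 (lactone oxygen, R), C6 (ring fusion, R) and C1 (methacrylate, S), and the fourth, C1′ (S), is separated from C1 only by the sp2 carbon C2. At C6 the carbon C8 is cis to O5 and trans to O1, whereas the matching carbon of shikimic acid carries its oxygen cis to the C1 oxygen and trans to the C5 oxygen, so C6 must be inverted while C–O is exchanged for C–C. The fragile groups are the two acrylate-type acceptors (α-methylene lactone and methacrylate), which do not survive nucleophilic base, stannyl radicals or hydride reagents, the allylic ester at C1, and the two primary alcohols that must be freed last without base. The real difficulties are the C6 configuration, the fully substituted C2 next to the C1 oxygen, and the control of C1′ from a distance. The key step exploits the O5–C5–C6 unit: a three-atom propargyl tether on O5 reaches a planar C6 radical only from the face of O5, so ring B closes cis whichever C6–O epimer is broken.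

## Logic of the disconnections

25 ⇒ 24. The two primary O–Si bonds at C10 and C4′ are cut. Both alcohols stay masked until every electrophilic group is in place, so 24 has no free hydroxyl. The forward step must be non-basic, because 25 holds two acceptors that add alkoxide.

24 ⇒ 23. The C7=O bond is removed and C7 returns to a CH2 group between O5 and the C8=C9 bond. An ether ring B can be closed by radical attack on an alkyne tether, which a lactone tether does poorly. The demand is site selectivity: the oxidant must take C7–H2 and leave the allylic C–H bonds around C2=C3. For that reason C1 already carries its electron-poor ester and C10 a bulky silyl group at this stage.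

23 ⇒ 21 + 22. The O1–acyl bond is cut. A methacrylate would not survive the stannane chain, so it is added after ring B exists. The forward acylation meets a hindered secondary allylic alcohol, but it is the only free hydroxyl in 21.

21 ⇒ 20. The O1–Si bond is cut. C1 needs a group that leaves while the primary silyl ethers stay, hence a triethylsilyl ether against tert-butyldiphenylsilyl ethers.

20 ⇒ 19. The C6–C8 bond is cut and ring B opens; C6 returns to a C–O bond with the configuration of shikimic acid. This removes one ring, one C–C bond and one stereocentre, and connects the bicycle to a chiral-pool cyclohexene. The forward step must cyclise faster than the radical is reduced, and it can only close cis.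

19 ⇒ 17 ⇒ 16. The thiocarbonyl group on O6 and the silyl group on O1 are removed. Both hydroxyls of 16 are secondary and cis, so the forward steps demand regioselective silylation of O1 and a C6 alkoxide that is trapped before the neighbouring silyl group can migrate.

16 ⇒ 15 ⇒ 13 + 14. The acetal across O1/O6 is restored and the O5–C7 ether bond is cut. Tying the only cis pair of oxygens in a five-membered acetal leaves O5 alone for alkylation. The alkyne can enter only after the hydrogenation. The acetal must later be hydrolysed in the presence of the primary silyl ethers, which is why these are tert-butyldiphenylsilyl and not tert-butyldimethylsilyl.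

13 ⇒ 12 ⇒ 11. The O10–Si bond is cut, and the two C–H bonds made by hydrogenation at C1′ and its methyl carbon are removed. With C1′ as an sp2 carbon, the C2–C1′ bond becomes an sp2–sp2 coupling. The forward hydrogenation must reduce only the 1,1-disubstituted alkene and choose one face; the free C10 hydroxyl is kept for this step as the anchor for the catalyst.

11 ⇒ 10 ⇒ 9 + 3. The C10 alcohol returns to the methyl ester and the C2–C1′ bond is cut between a ring boronate and a 2-iodoalkene. The ester is needed one step earlier as directing group, so it is reduced only after the coupling. The coupling must tolerate a fully substituted alkenyl boronate.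

9 ⇒ 6 ⇒ 4. The C2–B bond is cut back to C2–H, then the acetal and the methyl ester are removed. Bromination and dehydrobromination of the enoate cannot give a C2 halide, because the anti elimination of the trans-dibromide leads to the allylic bromide. The handle at C2 is therefore placed by ester-directed C–H borylation. The demand is metalation of a vinylic C–H bond that is flanked by the acetal-bearing C1.

3 ⇒ 2 ⇒ 1. The O–Si bond and then the C–I and C–H bonds across the alkyne are cut. The forward addition of HI must be Markovnikov.

## Other disconnections considered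

Alternative 1: The cut takes C2 out of ring A: the C1–C2 and C2–C3 bonds are traced to a one-carbon insertion into the C1=C3 bond of the cyclopentene lactone A1. Forward, dibromocarbene would add to the convex face of A1 to give the gem-dibromocyclopropane A2. Silver-assisted loss of bromide (AgClO4, aqueous acetone), disrotatory opening and capture of the bromoallyl cation by water at C1 would then give the 2-bromocyclohexenol A3.
- In its favour: the cis ring fusion is built into A1, since a bicyclo[3.3.0] lactone cannot be trans; on the C5/C6 relationship it is at least the equal of the chosen plan.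
- Better than the chosen plan: C7 is a carbonyl from the start, so no late C–H oxidation is needed, and C2 appears as a vinyl bromide, the coupling handle that the chosen plan has to create by C–H borylation.
- Against it: the cation has a tertiary terminus (C3) and a secondary one (C1), and water must choose C1 and the convex face; proton loss to a diene competes.
- Against it: A1 with its C3 substituent is not a commercial enantiopure compound, and silver perchlorate is a hazard on scale.
- Comparison: the side chain and C1′ would still have to be introduced exactly as here, and C9 would have to be added by enolate chemistry on a lactone that carries an allylic oxygen. Structurally it secures C6 as well as the radical route; mechanistically it replaces a stereoconvergent closure by a cation capture of uncertain regiochemistry; in step count it would probably be longer.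

Alternative 2: The cut is the C1–C6 bond. Forward, an N-heterocyclic carbene would convert the aldehyde C1 of the enal–butenolide A4 into an acyl anion equivalent that adds to C6 of the butenolide, closing ring A and giving the enone lactone A5.
- In its favour: the plan is convergent, uses no tin and no chromium, and has the lactone carbonyl in place.
- Equal to the chosen plan: C6 of A5 is α to the new ketone and can equilibrate to the more stable cis fusion, so C6 is again set by C5.
- Better than the chosen plan: C1′ could come from a stereodefined acyclic building block instead of a late hydrogenation.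
- Against it: enals under carbene catalysis tend to react through the homoenolate or acyl azolium channels and not as acyl anions, and the aldehyde of A4 sits on a fully substituted alkene carbon that bears a branched chain.
- Against it: A4 needs a tetrasubstituted alkene of defined geometry.
- Against it: the C1 carbonyl of A5 would have to accept hydride from the concave face to place O1 trans to C8, against the normal preference; C9 would still have to be introduced afterwards.
- Comparison: the step count would be similar, with more steps of uncertain selectivity after the key step than in the chosen plan.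

Alternative 3: The cuts are O5–C7 and C7–C8, with C7 supplied by carbon monoxide. Forward, the cis-2-ethynyl carbinol A6 would be carbonylated at O5 (PdCl2, PPh3, SnCl2, CO); the alkoxycarbonyl–palladium unit would add across the alkyne and protonolysis would give A7, the bis-silyl ether of the target.
- Better than the chosen plan: ring B would form at its final oxidation level with C9 in place, one desilylation from the target, and without tin or chromium; the endgame would be two to three steps shorter.
- Against it: the carbonylation is stereospecific and not stereoconvergent, so A6 must already hold the ethynyl group on C6 cis to O5 and trans to O1. That would mean a C–C bond formation with inversion at a secondary carbon flanked by two oxygen-bearing carbons, where elimination is the likely course.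
- Against it: the allylic methacrylate at C1 of A6 is exposed to zerovalent palladium and palladium hydrides formed under the carbonylation conditions, which could ionise or reduce it.
- Comparison: structurally the difficulty of C6 is moved upstream and not solved; mechanistically the ring closure itself is as well precedented as the radical one; in step economy the alternative is better after the key step and worse or unclear before it.

Key step: step 13

## Route

Step 1
Reactants: 1 pent-4-yn-1-ol
Product: 2 4-iodopent-4-en-1-ol
Conditions: NaI, Me3SiCl, H2O (0.5 equiv), MeCN, 0 °C to rt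
Reagents that add atoms: sodium iodide, [Na+].[I-]
Why: Markovnikov hydroiodination of a terminal alkyne by HI generated in the flask; iodide ends on the internal carbon through the more substituted vinyl cation, and the primary alcohol is recovered on aqueous work-up; no stereocentre is formed.

Step 2
Reactants: 2 4-iodopent-4-en-1-ol
Product: 3 tert-butyl[(4-iodopent-4-en-1-yl)oxy]diphenylsilane
Conditions: t-BuPh2SiCl, imidazole, CH2Cl2, 0 °C to rt
Reagents that add atoms: tert-butyl(chloro)diphenylsilane, CC(C)(C)[Si](Cl)(c1ccccc1)c1ccccc1
Why: Standard silylation of a primary alcohol; this silyl group is chosen because it survives the aqueous acetic acid of step 10 and the acidic methanolysis of step 14.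

Step 3
Reactants: 4 (−)-shikimic acid
Product: 6 methyl 3,4-O-isopropylidene shikimate, via methyl shikimate 5 (not isolated)
Conditions: MeOH, camphorsulfonic acid (cat.), reflux; evaporate; Me2C(OMe)2, acetone, rt; Et3N
Reagents that add atoms: methanol, CO; 2,2-dimethoxypropane, COC(C)(C)OC
Why: Fischer esterification followed by acid-catalysed transacetalisation; only the cis pair O1/O6 can close the five-membered dioxolane, which leaves the trans-disposed C5 hydroxyl free, and the three stereocentres of 4 are carried through unchanged.

Step 4
Reactants: 6 methyl 3,4-O-isopropylidene shikimate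
Product: 9 methyl 2-(pinacolboryl)-3,4-O-isopropylidene shikimate, via O5-pinacolboryl ether 7 (not isolated), via C2,O5-bis(pinacolboryl) ester 8 (not isolated)
Conditions: HBpin (1.1 equiv), octane, rt; then B2pin2, [Ir(OMe)(cod)]2 (cat.), AsPh3 (cat.), octane, 100 °C; MeOH
Reagents that add atoms: bis(pinacolato)diboron, CC1(C)OB(OC1(C)C)B1OC(C)(C)C(C)(C)O1
Why: Carbonyl-directed iridium-catalysed vinylic C–H borylation, a reaction established for 1-cycloalkenecarboxylates: the ester oxygen guides the iridium boryl species to C2–H, the only sp2 C–H bond and the one cis to the ester. The C5 hydroxyl is masked in the flask as its boryl ether and released by methanol; no stereocentre is formed.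

Step 5
Reactants: 9 methyl 2-(pinacolboryl)-3,4-O-isopropylidene shikimate; 3 tert-butyl[(4-iodopent-4-en-1-yl)oxy]diphenylsilane
Product: 10 methyl 2-[5-(tert-butyldiphenylsilyloxy)pent-1-en-2-yl]-3,4-O-isopropylidene shikimate
Conditions: Pd(OAc)2 (cat.), SPhos, K3PO4, THF/H2O, 45 °C
Reagents that add atoms: none
Why: Suzuki–Miyaura sp2–sp2 coupling of an alkenyl boronate with a 2-iodo-1-alkene; the electron-rich biarylphosphine serves the hindered, fully substituted C2 boronate and the phosphate base leaves the ester and the free hydroxyl alone; the C2–C1′ bond forms without a new stereocentre.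

Step 6
Reactants: 10 methyl 2-[5-(tert-butyldiphenylsilyloxy)pent-1-en-2-yl]-3,4-O-isopropylidene shikimate
Product: 11 diene diol with CH2OH at C3 and free C5–OH
Conditions: i-Bu2AlH (4 equiv), CH2Cl2, −78 to −20 °C; aq. potassium sodium tartrate
Reagents that add atoms: none
Why: 1,2-Reduction of the hindered, cross-conjugated enoate to the allylic alcohol C10–OH; the acetal and the silyl ether are inert to the aluminium hydride at low temperature.

Step 7
Reactants: 11 diene diol with CH2OH at C3 and free C5–OH
Product: 12 (1′S)-diol with the saturated side chain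
Conditions: H2 (40 bar), [Rh(nbd)(dppb)]BF4 (cat.), CH2Cl2, rt
Reagents that add atoms: none
Why: Hydroxyl-directed homogeneous hydrogenation: the allylic C10 hydroxyl binds the cationic rhodium diphosphine and delivers H2 from the C3 side to the 1,1-disubstituted C1′=CH2 bond only, the tetrasubstituted C2=C3 bond being inert to this catalyst. With O1 held pseudoaxial in the acetal, the chain on C1′ is expected to turn to the ring face opposite O1, and delivery from the C3 side to that rotamer gives 1′S; the high pressure suppresses alkene isomerisation.

Step 8
Reactants: 12 (1′S)-diol with the saturated side chain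
Product: 13 C10 tert-butyldiphenylsilyl ether of 12
Conditions: t-BuPh2SiCl (1.05 equiv), imidazole, CH2Cl2, −20 to 0 °C
Reagents that add atoms: tert-butyl(chloro)diphenylsilane, CC(C)(C)[Si](Cl)(c1ccccc1)c1ccccc1
Why: Selective silylation of the primary allylic hydroxyl in the presence of the secondary C5 hydroxyl, which is flanked by the acetal and reacts far more slowly with this bulky chlorosilane.

Step 9
Reactants: 13 C10 tert-butyldiphenylsilyl ether of 12; 14 propargyl bromide
Product: 15 C5 O-propargyl ether of 13
Conditions: NaH, Bu4NI (cat.), THF, 0 °C to rt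
Reagents that add atoms: none
Why: Williamson etherification of the only free hydroxyl with a reactive propargylic halide; the temperature is kept low so that the propargyl ether does not isomerise to the allenyl ether and the silyl groups do not migrate.

Step 10
Reactants: 15 C5 O-propargyl ether of 13
Product: 16 C1,C6-diol
Conditions: AcOH/H2O (4:1), 40 °C
Reagents that add atoms: none
Why: Mild acid hydrolysis of the isopropylidene acetal through the oxocarbenium ion at the acetal carbon, so the allylic C1–O bond is not ionised; both tert-butyldiphenylsilyl ethers and the propargyl ether are stable to aqueous acetic acid.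

Step 11
Reactants: 16 C1,C6-diol
Product: 17 C1 O-triethylsilyl ether of 16
Conditions: Et3SiCl (1.05 equiv), imidazole, CH2Cl2, −40 °C
Reagents that add atoms: chlorotriethylsilane, CC[Si](Cl)(CC)CC
Why: Regioselective monosilylation: the allylic O1–H is expected to react before O6–H, which is flanked on both sides by oxygen-bearing carbons, the order known for the 3- and 4-hydroxyls of shikimate esters; low temperature and one equivalent of chlorosilane limit bis-silylation.

Step 12
Reactants: 17 C1 O-triethylsilyl ether of 16
Product: 19 O6 S-methyl dithiocarbonate of 17, via sodium xanthate 18 (not isolated)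
Conditions: NaN(SiMe3)2 (1.05 equiv), CS2 (5 equiv), THF, −78 °C; MeI, −78 to −20 °C
Reagents that add atoms: carbon disulfide, S=C=S; iodomethane, CI
Why: Xanthate formation, the first stage of a Barton–McCombie sequence: the C6 alkoxide is generated at −78 °C in excess CS2 so that it is trapped as the dithiocarbonate salt before the neighbouring triethylsilyl group can migrate, and S-methylation fixes it. The C6 configuration is retained but is of no consequence later.

Step 13
Reactants: 19 O6 S-methyl dithiocarbonate of 17
Product: 20 cis-fused 3-methylenetetrahydrofuran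
Conditions: Bu3SnH (1.3 equiv) and AIBN (0.2 equiv) added over 6 h to 19 in degassed benzene (0.01 M), 80 °C
Reagents that add atoms: none
Why: Barton–McCombie radical generation followed by 5-exo-dig cyclisation, the known tin hydride route from propargyl ethers to 3-methylenetetrahydrofurans. Bu3Sn• adds to the thiocarbonyl sulfur of 19, the adduct fragments at the C6–O bond, and the secondary C6 radical attacks the internal alkyne carbon C8 of the O5 propargyl ether, forming C6–C8 and ring B; the vinyl radical at C9 then takes hydrogen from Bu3SnH to leave the exocyclic methylene and carry the chain. Ring B closes in the 5-exo-dig mode, favoured over 6-endo attack at C9 by the short O5–C7 tether and by the oxygen in the chain. The new stereocentre C6 is controlled by C5: a five-membered ring annulated through O5–C7–C8 can only be cis-fused, so C8 arrives on the face of O5 and the configuration of the broken C6–O bond is erased. The step needs ring closure to outrun hydrogen transfer to the C6 radical, which high dilution and slow addition of the stannane secure, and it needs the stannyl radical to choose C=S over the terminal alkyne, which its thiophilicity ensures. C1, C5 and C1′ are not radical sites, and the silyl ethers, the tetrasubstituted alkene and the allylic C1–O bond are inert under these neutral conditions.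

Step 14
Reactants: 20 cis-fused 3-methylenetetrahydrofuran
Product: 21 C1 alcohol
Conditions: PPTS (cat.), MeOH/CH2Cl2, 0 °C to rt
Reagents that add atoms: none
Why: Acid-catalysed methanolysis of the secondary triethylsilyl ether; the two tert-butyldiphenylsilyl ethers are far slower under these conditions and the allylic ether of ring B tolerates mild acid.

Step 15
Reactants: 21 C1 alcohol; 22 methacrylic anhydride
Product: 23 C1 methacrylate
Conditions: Et3N, DMAP (cat.), BHT (trace), CH2Cl2, 0 °C to rt
Reagents that add atoms: none
Why: DMAP-catalysed acylation of the only free hydroxyl with retention at C1; the acylpyridinium intermediate is reactive enough for this hindered secondary allylic alcohol and the radical inhibitor protects the methacrylate.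

Step 16
Reactants: 23 C1 methacrylate
Product: 24 bis(tert-butyldiphenylsilyl) ether of the target
Conditions: CrO3, 3,5-dimethylpyrazole (15 equiv each), CH2Cl2, −20 °C
Reagents that add atoms: chromium trioxide, O=[Cr](=O)=O
Why: Allylic oxidation with the CrO3–3,5-dimethylpyrazole complex, the established conversion of 3-methylenetetrahydrofurans into α-methylene-γ-butyrolactones: C7–H2 is activated by both the C8=C9 bond and O5 and is sterically open. Run after the acylation, C1–H carries an electron-poor ester and C10 is shielded by its bulky silyl group; no stereocentre is touched.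

Step 17
Reactants: 24 bis(tert-butyldiphenylsilyl) ether of the target
Product: 25 (3aR,4S,7aR)-6-(hydroxymethyl)-5-[(2S)-5-hydroxypentan-2-yl]-3-methylidene-2-oxo-2,3,3a,4,7,7a-hexahydro-1-benzofuran-4-yl 2-methylprop-2-enoate
Conditions: HF·pyridine, pyridine, THF, 0 °C to rt
Reagents that add atoms: none
Why: Fluoride cleavage of both primary silyl ethers under buffered, weakly acidic conditions, chosen because basic fluoride would generate alkoxides that add to the two acrylate-type acceptors; O1 and O10 lie on opposite sides of the C2=C3 bond, so acyl migration is not expected.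

## Compound list

1 | pent-4-yn-1-ol | C#CCCCO | starting material
2 | 4-iodopent-4-en-1-ol | C=C(I)CCCO | intermediate
3 | tert-butyl[(4-iodopent-4-en-1-yl)oxy]diphenylsilane | C=C(I)CCCO[Si](c1ccccc1)(c1ccccc1)C(C)(C)C | intermediate
4 | (−)-shikimic acid, (3R,4S,5R)-3,4,5-trihydroxycyclohex-1-ene-1-carboxylic acid | C1[C@H]([C@@H]([C@@H](C=C1C(=O)O)O)O)O | starting material
5 | methyl shikimate, methyl (3R,4S,5R)-3,4,5-trihydroxycyclohex-1-ene-1-carboxylate | COC(=O)C1=C[C@@H](O)[C@@H](O)[C@H](O)C1 | intermediate
6 | methyl 3,4-O-isopropylidene shikimate (acetal across O1/O6 of ring A, free C5–OH, CO2Me on C3, H on C2) | CC1(C)O[C@@H]2C=C(C(=O)OC)C[C@@H](O)[C@@H]2O1 | intermediate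
7 | O5-(pinacolboryl) ether of 6 | CC1(C)O[C@@H]2C=C(C(=O)OC)C[C@@H](OB3OC(C)(C)C(C)(C)O3)[C@@H]2O1 | intermediate
8 | C2,O5-bis(pinacolboryl) derivative of 6 | CC1(C)O[C@@H]2C(B3OC(C)(C)C(C)(C)O3)=C(C(=O)OC)C[C@@H](OB3OC(C)(C)C(C)(C)O3)[C@@H]2O1 | intermediate
9 | methyl 2-(pinacolboryl)-3,4-O-isopropylidene shikimate (boron on C2, free C5–OH) | CC1(C)O[C@@H]2C(B3OC(C)(C)C(C)(C)O3)=C(C(=O)OC)C[C@@H](O)[C@@H]2O1 | intermediate
10 | methyl 2-[5-(tert-butyldiphenylsilyloxy)pent-1-en-2-yl]-3,4-O-isopropylidene shikimate | CC1(C)O[C@@H]2C(C(=C)CCCO[Si](c3ccccc3)(c3ccccc3)C(C)(C)C)=C(C(=O)OC)C[C@@H](O)[C@@H]2O1 | intermediate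
11 | diene diol: 10 with CO2Me reduced to CH2OH (C10–OH and C5–OH free, acetal retained) | CC1(C)O[C@@H]2C(C(=C)CCCO[Si](c3ccccc3)(c3ccccc3)C(C)(C)C)=C(CO)C[C@@H](O)[C@@H]2O1 | intermediate
12 | (1′S)-diol: 11 with C1′=CH2 hydrogenated to (S)-CH(CH3) | CC1(C)O[C@@H]2C([C@@H](C)CCCO[Si](c3ccccc3)(c3ccccc3)C(C)(C)C)=C(CO)C[C@@H](O)[C@@H]2O1 | intermediate
13 | C10 tert-butyldiphenylsilyl ether of 12 (C5–OH free) | CC1(C)O[C@@H]2C([C@@H](C)CCCO[Si](c3ccccc3)(c3ccccc3)C(C)(C)C)=C(CO[Si](c3ccccc3)(c3ccccc3)C(C)(C)C)C[C@@H](O)[C@@H]2O1 | intermediate
14 | propargyl bromide (3-bromoprop-1-yne) | C#CCBr | starting material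
15 | C5 O-(prop-2-yn-1-yl) ether of 13 | CC1(C)O[C@@H]2C([C@@H](C)CCCO[Si](c3ccccc3)(c3ccccc3)C(C)(C)C)=C(CO[Si](c3ccccc3)(c3ccccc3)C(C)(C)C)C[C@@H](OCC#C)[C@@H]2O1 | intermediate
16 | C1,C6-diol from 15 (hydroxyls cis, C5 propargyl ether trans to C6–OH) | O[C@@H]1C([C@@H](C)CCCO[Si](c2ccccc2)(c2ccccc2)C(C)(C)C)=C(CO[Si](c2ccccc2)(c2ccccc2)C(C)(C)C)C[C@@H](OCC#C)[C@@H]1O | intermediate
17 | C1 O-triethylsilyl ether of 16 (C6–OH free) | CC[Si](CC)(CC)O[C@@H]1C([C@@H](C)CCCO[Si](c2ccccc2)(c2ccccc2)C(C)(C)C)=C(CO[Si](c2ccccc2)(c2ccccc2)C(C)(C)C)C[C@@H](OCC#C)[C@@H]1O | intermediate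
18 | sodium O-alkyl dithiocarbonate at O6 of 17 | CC[Si](CC)(CC)O[C@@H]1C([C@@H](C)CCCO[Si](c2ccccc2)(c2ccccc2)C(C)(C)C)=C(CO[Si](c2ccccc2)(c2ccccc2)C(C)(C)C)C[C@@H](OCC#C)[C@@H]1OC(=S)[S-].[Na+] | intermediate
19 | O6 S-methyl dithiocarbonate (xanthate) of 17, precursor of the key step | CC[Si](CC)(CC)O[C@@H]1C([C@@H](C)CCCO[Si](c2ccccc2)(c2ccccc2)C(C)(C)C)=C(CO[Si](c2ccccc2)(c2ccccc2)C(C)(C)C)C[C@@H](OCC#C)[C@@H]1OC(=S)SC | intermediate
20 | cis-fused 3-methylenetetrahydrofuran with C1–OSiEt3, product of the key step | CC[Si](CC)(CC)O[C@@H]1C([C@@H](C)CCCO[Si](c3ccccc3)(c3ccccc3)C(C)(C)C)=C(CO[Si](c3ccccc3)(c3ccccc3)C(C)(C)C)C[C@H]2OCC(=C)[C@@H]12 | intermediate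
21 | C1 alcohol from 20 | O[C@@H]1C([C@@H](C)CCCO[Si](c3ccccc3)(c3ccccc3)C(C)(C)C)=C(CO[Si](c3ccccc3)(c3ccccc3)C(C)(C)C)C[C@H]2OCC(=C)[C@@H]12 | intermediate
22 | methacrylic anhydride | CC(=C)C(=O)OC(=O)C(C)=C | starting material
23 | C1 methacrylate of 21 | C=C(C)C(=O)O[C@@H]1C([C@@H](C)CCCO[Si](c3ccccc3)(c3ccccc3)C(C)(C)C)=C(CO[Si](c3ccccc3)(c3ccccc3)C(C)(C)C)C[C@H]2OCC(=C)[C@@H]12 | intermediate
24 | bis(tert-butyldiphenylsilyl) ether of the target (α-methylene lactone) | C=C(C)C(=O)O[C@@H]1C([C@@H](C)CCCO[Si](c3ccccc3)(c3ccccc3)C(C)(C)C)=C(CO[Si](c3ccccc3)(c3ccccc3)C(C)(C)C)C[C@H]2OC(=O)C(=C)[C@@H]12 | intermediate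
25 | (3aR,4S,7aR)-6-(hydroxymethyl)-5-[(2S)-5-hydroxypentan-2-yl]-3-methylidene-2-oxo-2,3,3a,4,7,7a-hexahydro-1-benzofuran-4-yl 2-methylprop-2-enoate | C=C(C)C(=O)O[C@@H]1C([C@@H](C)CCCO)=C(CO)C[C@H]2OC(=O)C(=C)[C@@H]12 | target

## Step count and least certain steps

Total step count: 17 (steps 1–2 for fragment 3, steps 3–17 from 4). Longest linear sequence: 15 steps (steps 3 to 17).

**Step 13 (key step).** The most likely failure is hydrogen transfer to the C6 radical before ring closure, giving plain deoxygenation at C6, or addition of the stannyl radical to the terminal alkyne. Both compete with a unimolecular closure of a hindered secondary radical. The fallback sets out from 17 and returns at 20. The C6 hydroxyl of 17 is replaced with inversion (I2, PPh3, imidazole, toluene) to give the C6 iodide F1. F1 is cyclised by iodine atom transfer (Et3B, trace air, benzene, rt) to the (iodomethylene)tetrahydrofuran F2; no hydrogen donor is present, so reduction cannot precede ring closure, and the same tether enforces the cis fusion. The vinyl iodide F2 is then reduced with Bu3SnH and Et3B at 0 °C to 20.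

**Step 4.** The most likely failure is slow or incomplete C–H metalation, because C2–H is flanked by the acetal-bearing C1, together with loss of boron from the β-boryl enoate on work-up. The fallback sets out from 6 and 3 and returns at 10. Compound 6 is silylated (Me3SiCl, Et3N) to the O5 trimethylsilyl ether F3. Compound 3 is converted by iodine–lithium exchange (t-BuLi, Et2O, −78 °C) into the alkenyllithium F4 and then with CuI into the lithium dialkenylcuprate F5, which adds to C2 of F3 anti to the C1 oxygen. The ester enolate is trapped with PhSeBr to give the α-phenylselanyl ester F6. Oxidation (H2O2, pyridine, 0 °C) with syn elimination toward the C2 hydrogen gives the dienoate F7, and citric acid in methanol cleaves its trimethylsilyl ether to give 10.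

**Step 7.** The most likely failure is low facial selectivity at C1′: the directing hydroxyl sits on the stereochemically neutral C10, and the ring stereocentres bias the two rotamers of the alkene only weakly. Isomerisation of the 1,1-disubstituted alkene is a second risk. The fallback sets out from 11 and returns at 13. The C10 hydroxyl of 11 is silylated first (t-BuPh2SiCl, imidazole) to the silylated diene F8, which removes the directing group. F8 is hydrogenated with a chiral cationic iridium phosphine–oxazoline catalyst, [Ir(cod)((S)-tBu-PHOX)]B[3,5-(CF3)2C6H3]4 or its enantiomer (H2, CH2Cl2), so that the face is chosen by the catalyst and not by the substrate. The antipode matched to the 1′S face is used and the product is 13.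

**Step 11.** The most likely failure is silylation at O6 or at both oxygens, because the side chain on C2 crowds O1. The fallback sets out from 16 and returns at 21. Compound 16 is converted with MeC(OMe)3 and PPTS into the cyclic orthoacetate F9. Hydrolysis with aqueous acetic acid opens it toward the axial ester and gives the C1 acetate F10 with free C6–OH, independent of steric accessibility. PhOC(S)Cl, pyridine and DMAP give the C6 O-phenyl thionocarbonate F11. The tin hydride cyclisation of step 13 then gives the cyclised acetate F12, and K2CO3 in methanol removes the acetate to give 21.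

**Step 12.** The most likely failure is migration of the triethylsilyl group from O1 to the C6 alkoxide before capture by CS2, or deprotonation of the alkyne. The fallback sets out from 17 and returns at 20. Compound 17 is heated with 1,1′-thiocarbonyldiimidazole and DMAP in toluene, with no alkoxide formed, to give the C6 imidazol-1-ylthiocarbonyl derivative F13. F13 undergoes the same radical cyclisation as 19 with Bu3SnH and AIBN and gives 20.

**Step 16.** The most likely failure is competing oxidation at the allylic positions of the C2=C3 bond (C4, C10) or over-oxidation, because hexavalent chromium does not distinguish sharply between two allylic systems. The fallback sets out from 23 and returns at 24. The more electron-rich tetrasubstituted C2=C3 bond is masked as the epoxide F14 (m-chloroperbenzoic acid, NaHCO3, CH2Cl2, −20 °C; either face, since the configuration is lost again). The oxidation with CrO3 and 3,5-dimethylpyrazole is then run on the only remaining allylic system to give the epoxy lactone F15. The epoxide is finally deoxygenated stereospecifically with Re2O7 (cat.) and P(OPh)3 to return 24.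

## Further compounds

F1 | step 13 | C6 iodide from 17 (inverted at C6) | CC[Si](CC)(CC)O[C@@H]1C([C@@H](C)CCCO[Si](c2ccccc2)(c2ccccc2)C(C)(C)C)=C(CO[Si](c2ccccc2)(c2ccccc2)C(C)(C)C)C[C@@H](OCC#C)[C@H]1I
F2 | step 13 | cis-fused 3-(iodomethylene)tetrahydrofuran (mixture of alkene isomers) | CC[Si](CC)(CC)O[C@@H]1C([C@@H](C)CCCO[Si](c3ccccc3)(c3ccccc3)C(C)(C)C)=C(CO[Si](c3ccccc3)(c3ccccc3)C(C)(C)C)C[C@H]2OCC(=CI)[C@@H]12
F3 | step 4 | O5 trimethylsilyl ether of 6 | CC1(C)O[C@@H]2C=C(C(=O)OC)C[C@@H](O[Si](C)(C)C)[C@@H]2O1
F4 | step 4 | [5-(tert-butyldiphenylsilyloxy)pent-1-en-2-yl]lithium | [Li]C(=C)CCCO[Si](c1ccccc1)(c1ccccc1)C(C)(C)C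
F5 | step 4 | lithium bis[5-(tert-butyldiphenylsilyloxy)pent-1-en-2-yl]cuprate | [Li+].C=C(CCCO[Si](c1ccccc1)(c1ccccc1)C(C)(C)C)[Cu-]C(=C)CCCO[Si](c1ccccc1)(c1ccccc1)C(C)(C)C
F6 | step 4 | α-phenylselanyl ester: conjugate adduct at C2 with PhSe on C3 | CC1(C)O[C@@H]2[C@@H](C(=C)CCCO[Si](c3ccccc3)(c3ccccc3)C(C)(C)C)[C@](C(=O)OC)([Se]c3ccccc3)C[C@@H](O[Si](C)(C)C)[C@@H]2O1
F7 | step 4 | O5 trimethylsilyl ether of 10 | CC1(C)O[C@@H]2C(C(=C)CCCO[Si](c3ccccc3)(c3ccccc3)C(C)(C)C)=C(C(=O)OC)C[C@@H](O[Si](C)(C)C)[C@@H]2O1
F8 | step 7 | C10 tert-butyldiphenylsilyl ether of diene 11 | CC1(C)O[C@@H]2C(C(=C)CCCO[Si](c3ccccc3)(c3ccccc3)C(C)(C)C)=C(CO[Si](c3ccccc3)(c3ccccc3)C(C)(C)C)C[C@@H](O)[C@@H]2O1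
F9 | step 11 | cyclic methyl orthoacetate across O1/O6 of 16 (mixture at the orthoester carbon) | COC1(C)O[C@@H]2C([C@@H](C)CCCO[Si](c3ccccc3)(c3ccccc3)C(C)(C)C)=C(CO[Si](c3ccccc3)(c3ccccc3)C(C)(C)C)C[C@@H](OCC#C)[C@@H]2O1
F10 | step 11 | C1 acetate of 16 with free C6–OH | CC(=O)O[C@@H]1C([C@@H](C)CCCO[Si](c2ccccc2)(c2ccccc2)C(C)(C)C)=C(CO[Si](c2ccccc2)(c2ccccc2)C(C)(C)C)C[C@@H](OCC#C)[C@@H]1O
F11 | step 11 | C6 O-phenyl thionocarbonate of F10 | CC(=O)O[C@@H]1C([C@@H](C)CCCO[Si](c2ccccc2)(c2ccccc2)C(C)(C)C)=C(CO[Si](c2ccccc2)(c2ccccc2)C(C)(C)C)C[C@@H](OCC#C)[C@@H]1OC(=S)Oc2ccccc2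
F12 | step 11 | cis-fused 3-methylenetetrahydrofuran with C1 acetate | CC(=O)O[C@@H]1C([C@@H](C)CCCO[Si](c3ccccc3)(c3ccccc3)C(C)(C)C)=C(CO[Si](c3ccccc3)(c3ccccc3)C(C)(C)C)C[C@H]2OCC(=C)[C@@H]12
F13 | step 12 | C6 O-(imidazol-1-ylthiocarbonyl) derivative of 17 | CC[Si](CC)(CC)O[C@@H]1C([C@@H](C)CCCO[Si](c2ccccc2)(c2ccccc2)C(C)(C)C)=C(CO[Si](c2ccccc2)(c2ccccc2)C(C)(C)C)C[C@@H](OCC#C)[C@@H]1OC(=S)n2ccnc2
F14 | step 16 | C2,C3-epoxide of 23 (either face) | C=C(C)C(=O)O[C@@H]1C2([C@@H](C)CCCO[Si](c4ccccc4)(c4ccccc4)C(C)(C)C)OC2(CO[Si](c4ccccc4)(c4ccccc4)C(C)(C)C)C[C@H]3OCC(=C)[C@@H]13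
F15 | step 16 | C2,C3-epoxide of 24 | C=C(C)C(=O)O[C@@H]1C2([C@@H](C)CCCO[Si](c4ccccc4)(c4ccccc4)C(C)(C)C)OC2(CO[Si](c4ccccc4)(c4ccccc4)C(C)(C)C)C[C@H]3OC(=O)C(=C)[C@@H]13
A1 | alternative 1 | cis-fused cyclopentene lactone with CH2OSi(t-Bu)Ph2 on the alkene carbon C3 | O=C1C[C@H]2C=C(CO[Si](c3ccccc3)(c3ccccc3)C(C)(C)C)C[C@H]2O1
A2 | alternative 1 | gem-dibromocyclopropane from A1 (CBr2 on the convex face, spanning C1 and C3) | BrC1(Br)[C@H]2[C@@H]3CC(=O)O[C@@H]3C[C@@]12CO[Si](c4ccccc4)(c4ccccc4)C(C)(C)C
A3 | alternative 1 | 2-bromocyclohexenol fused to the cis-lactone | O[C@@H]1C(Br)=C(CO[Si](c2ccccc2)(c2ccccc2)C(C)(C)C)C[C@H]2OC(=O)C[C@@H]12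
A4 | alternative 2 | enal (C1 aldehyde, C2=C3) tethered through C4 to C5 of furan-2(5H)-one | O=C/C([C@@H](C)CCCO[Si](C)(C)C(C)(C)C)=C(CO[Si](C)(C)C(C)(C)C)\C[C@H]1OC(=O)C=C1
A5 | alternative 2 | cis-fused enone lactone | O=C1C([C@@H](C)CCCO[Si](C)(C)C(C)(C)C)=C(CO[Si](C)(C)C(C)(C)C)C[C@H]2OC(=O)C[C@@H]12
A6 | alternative 3 | cis-2-ethynyl carbinol (C5–OH, C6–C≡CH) with C1 methacrylate | C=C(C)C(=O)O[C@@H]1C([C@@H](C)CCCO[Si](C)(C)C(C)(C)C)=C(CO[Si](C)(C)C(C)(C)C)C[C@@H](O)[C@H]1C#C
A7 | alternative 3 | bis(tert-butyldimethylsilyl) ether of the target | C=C(C)C(=O)O[C@@H]1C([C@@H](C)CCCO[Si](C)(C)C(C)(C)C)=C(CO[Si](C)(C)C(C)(C)C)C[C@H]2OC(=O)C(=C)[C@@H]12
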